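## Analysis of the target

Target 27 is a 1H-isochromen-6-one. Ring A (O2, C1, C8a, C4a, C4, C3) is a 2H-pyran whose enol ether C3=C4 carries the dienyl side chain. Ring B (C4a, C5, C6, C7, C8, C8a) is a cyclohexenone with chlorine on C5 and the ketone at C6, so O2–C3=C4–C4a=C5–C6=O forms one push–pull chromophore. Ring B carries three contiguous stereocentres: the tertiary carbinol C7 (methyl, hydroxyl), the secondary carbinol C8 and the ring-fusion methine C8a. The C7 hydroxyl, the C8 hydroxyl and the C1 methylene lie on the same face (7R,8R,8aS). The side chain is a (1E,3E)-diene ending in an anti methyl/hydroxyl pair (5R,6S); it is too far from the ring for relay of chirality and has to come from its own enantiopure fragment. The sensitive groups are the dienol ether of ring A (acid), the α-ketol C6/C7 (base, acyloin shifts), the C8a–H bond (vinylogous α-position of the ketone) and the chloro-enone (nucleophiles). The difficulty is the all-cis triad ending in a quaternary carbinol next to a carbonyl, combined with a chlorine that cannot be introduced chemoselectively once the electron-rich diene is in place. The strategy rests on one feature: the unit C6(=O)–C7(CH3)(OH) of ring B is the ring-enlarged isomer of a cyclopent-2-enol whose carbinol carbon C6, flanked by C5 and C8, bears an acetyl group made of C7 and its methyl.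

## Retrosynthetic reasoning

Abbreviations: TBS = tert-butyldimethylsilyl, TIPS = triisopropylsilyl, TMS = trimethylsilyl.

27 ⇒ 26 (O2–C3). Ring A is opened at the enol ether, giving the monocyclic ynenone 26 with a free C1 hydroxyl. This bond is made last because the dienol ether is the most acid-labile part of 27. The forward step must be a 6-endo attack of O2 on C3 rather than a 5-exo attack on C4. In-plane attack cannot pass through a conjugated allenolate inside a six-membered ring, so a soft π-acid is planned; the donor diene on C3 and the acceptor enone on C4 then direct oxygen to C3.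

26 ⇒ 25 (protecting groups). The four hydroxyls are reduced to one free tertiary hydroxyl (C7) and three silyl ethers, removed together by fluoride. C8 carries TIPS, C1 and the side chain carry TBS.

25 ⇒ 24 (C7–C8, key step). The bond C7–C8 is cut and C8 is re-attached to C6. This turns the cyclohexenone into the 1-acetylcyclopent-2-enol 24 and removes the quaternary stereocentre C7 from the problem. The forward reaction has to move C8, not the vinylic C5, and has to deliver C8 to the acetyl face that leaves the new hydroxyl cis to O8.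

24 ⇒ 20 + 21 (C6–C7). The acetyl group is an acyl anion equivalent, 22, made from 21. It must add to the C6 ketone of 20 trans to the C8 silyloxy group. Both substituents of 20 (O8 and C1) shield the same face, so the facial bias is reinforced.

20 ⇒ 19 ⇒ 17 + 6 (C4–C4a). The alkyne is attached by 1,2-addition of acetylide 18 (from 6) to the ketone at C4a of 17, followed by oxidative 1,3-transposition that moves the oxygen to C6 and the double bond to C4a=C5. Chlorine is already on C5 in 17. Once the diene side chain is present no electrophilic chlorination would be selective, and a β,β-disubstituted ynenone does not undergo addition–elimination halogenation.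

17 ⇒ 16 ⇒ 15 ⇒ 13 ⇒ 12 (C5–Cl and the C4a oxygen). The 2-chloro enone comes from enone 16 by chlorine addition and elimination. Enone 16 comes from cyclopentene 12 by epoxidation, selenide opening at the less hindered C5, selenoxide elimination towards C6 and oxidation. The two carbonyl positions of the ring (C4a now, C6 later) are thus oxidised one after the other, and their regiochemistry is never in question.

12 ⇒ 11 ⇒ 10 ⇒ 9 ⇒ 8 ⇒ 7 (C8a–C1). The hydroxymethyl carbon is placed on C8a by a [2,3]-sigmatropic shift from the oxygen on C5 of 10. The shift is suprafacial, and in 9 that oxygen is cis to O8, so C1 arrives cis to O8. The absolute configuration is that of the enzymatically derived monoacetate 7. An alternative that builds the ring by enolate hydroxymethylation and enolate hydroxylation of an achiral five-membered precursor was set aside: it gives the trans C8/C8a pair and has no reliable enantioselective variant. O8 is protected as TIPS rather than TBS. In the alkoxide of 9, a silyl shift between the two cis oxygens would interconvert enantiomers, and the same bulk later suppresses silyl transfer to the neighbouring tertiary alkoxide.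

6 ⇒ 5 ⇒ 4 ⇒ 3 ⇒ 2 ⇒ 1 (side chain). The enyne is cut at the disubstituted alkene (phosphonate olefination of enal 5) and the trisubstituted alkene at its double bond (stabilised ylide on aldehyde 4). The anti methyl/hydroxyl pair comes from chelate-controlled methylation of the dianion of 1.

## Alternatives that were turned down

Alternative 1: Both rings are cut at once, at O2–C1 and C4a–C8a. In the forward direction an amine base isomerises the acyclic ynedione A1 to the 1,3-diacylallene A2. The oxadiene O2=C3–C4=C4a of A2 then adds on heating to the vinyl group attached to C8, giving the deschloro bicycle A3.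
- For: it is the shortest of all options, it forms a C–O bond, a C–C bond and two rings in one step, and the C7/C8 diol can come from a simple acetonide fragment. On step economy it is stronger than the chosen route.
- Against: C8a is created in the cycloaddition with only the neighbouring acetonide to control the face. The dienophile is an unactivated vinyl group, so heat is needed, while A2 is the kind of allenyl ketone that cycloisomerises to furans or adds the amine. A3 has no chlorine, so C5 would have to be chlorinated with the diene side chain present.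
- Comparison: the chosen route is longer, but it fixes C8a before any ring-forming step by a stereospecific sigmatropic shift and carries chlorine from a simple enone.

Alternative 2: The cuts are C4–C4a and O2–C3. A zerovalent palladium complex with a monovalent copper salt couples the ring B enol triflate A4 with the free-hydroxyl dienyne A5, and the C1 hydroxyl closes ring A in the same pot to give acetonide A6.
- For: it is the most convergent plan, the coupling is dependable, the side chain enters last and unprotected, and the ring A closure is the same as in the chosen route. On convergence it is stronger.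
- Against: the difficulty moves into A4. It is a fully substituted ring B with all three stereocentres and a regiodefined triflate, derived from an unsymmetrical 2-chloro-1,3-dione whose two carbonyls have to be told apart. C8a sits α to one of them and bears a β-hydroxymethyl group, so epimerisation and elimination threaten. The quaternary carbinol C7 still has to be built by some other means.
- Comparison: the chosen route never has both carbonyls present at once, and it creates C7 in the step that also forms ring B.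

Alternative 3: Ring A is cut at C3=C4. A tertiary amine turns the C4 phosphonium salt A7 into a vinylogous stabilised ylide, which on heating olefinates the ester carbonyl of the dienoate on O1 to give A8.
- For: the closure needs no metal, has no 5-exo/6-endo ambiguity, and the side chain is attached by a simple acylation.
- Against: a doubly stabilised ylide attacking a conjugated ester carbonyl is a slow pairing. The ylide is ambident. Prolonged heating with base endangers C8a, which is γ to the ketone. A7 again requires the complete chiral ring B plus an extra halomethyl group on C4a.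
- Comparison: in the chosen route the alkyne delivers C3 and C4 at the right oxidation level to a ring that is still five-membered and robust. The price is a longer linear sequence.

Key step: step 18

Assumption: compounds 1, 7 and 21 and the reagents named in the Conditions lines, including Bu3SnCH2I and the silylated propargyl phosphonate, are taken as purchasable.

## Route

Step 1
Reactants: 1 ethyl (S)-3-hydroxybutanoate
Product: 2 ethyl (2S,3S)-3-hydroxy-2-methylbutanoate
Conditions: LiN(i-Pr)2 (2.2 equiv), THF, −78 to −20 °C; MeI, DMPU, −78 to 0 °C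
Reagents that add atoms: iodomethane, CI
Why: Fráter–Seebach alkylation; the lithium alkoxide–enolate chelate is methylated on the face away from the C3 methyl group, which should give the anti (2S,3S) isomer.

Step 2
Reactants: 2 ethyl (2S,3S)-3-hydroxy-2-methylbutanoate
Product: 3 ethyl (2S,3S)-3-(TBSO)-2-methylbutanoate
Conditions: t-BuMe2SiCl, imidazole, DMF, rt
Reagents that add atoms: tert-butyldimethylsilyl chloride, CC(C)(C)[Si](C)(C)Cl
Why: Standard silylation of a secondary alcohol; the ether survives the hydride, ylide and organolithium steps that follow.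

Step 3
Reactants: 3 ethyl (2S,3S)-3-(TBSO)-2-methylbutanoate
Product: 4 (2S,3S)-3-(TBSO)-2-methylbutanal
Conditions: i-Bu2AlH, CH2Cl2, −78 °C
Reagents that add atoms: none
Why: Partial ester reduction; the aluminium hemiacetal is stable at −78 °C and releases the aldehyde on work-up, and the crude aldehyde is used at once to protect its α-stereocentre.

Step 4
Reactants: 4 (2S,3S)-3-(TBSO)-2-methylbutanal
Product: 5 (2E,4R,5S)-5-(TBSO)-2,4-dimethylhex-2-enal
Conditions: Ph3P=C(CH3)CHO, toluene, 90 °C
Reagents that add atoms: 2-(triphenylphosphoranylidene)propanal, CC(C=O)=P(c1ccccc1)(c1ccccc1)c1ccccc1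
Why: Wittig olefination with a stabilised formyl ylide, which should give the E trisubstituted enal under thermodynamic control without touching the allylic stereocentre.

Step 5
Reactants: 5 (2E,4R,5S)-5-(TBSO)-2,4-dimethylhex-2-enal
Product: 6 trimethyl[(3E,5E,7R,8S)-8-(TBSO)-5,7-dimethylnona-3,5-dien-1-yn-1-yl]silane
Conditions: (EtO)2P(O)CH2C≡CSiMe3, LiN(SiMe3)2, THF, −78 to 0 °C
Reagents that add atoms: diethyl [3-(trimethylsilyl)prop-2-yn-1-yl]phosphonate, CCOP(=O)(CC#C[Si](C)(C)C)OCC
Why: Horner–Wadsworth–Emmons olefination with a propargylic phosphonate; the stabilised anion should deliver the E enyne and the silyl cap prevents allene formation.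

Step 6
Reactants: 7 (1S,4R)-cis-4-acetoxycyclopent-2-en-1-ol
Product: 8 (1R,4S)-4-(TIPSO)cyclopent-2-en-1-yl acetate
Conditions: i-Pr3SiOTf, 2,6-lutidine, CH2Cl2, 0 °C
Reagents that add atoms: triisopropylsilyl trifluoromethanesulfonate, CC(C)[Si](C(C)C)(C(C)C)OS(=O)(=O)C(F)(F)F
Why: Silylation under non-basic conditions, so the acetate cannot migrate; the bulky TIPS group is chosen because it does not shift between the two cis oxygens in step 8.

Step 7
Reactants: 8 (1R,4S)-4-(TIPSO)cyclopent-2-en-1-yl acetate
Product: 9 (1R,4S)-4-(TIPSO)cyclopent-2-en-1-ol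
Conditions: K2CO3, MeOH, 0 °C
Reagents that add atoms: none
Why: Transesterification to methyl acetate frees the allylic alcohol; no stereocentre is touched.

Step 8
Reactants: 9 (1R,4S)-4-(TIPSO)cyclopent-2-en-1-ol
Product: 10 tributyl({[(1R,4S)-4-(TIPSO)cyclopent-2-en-1-yl]oxy}methyl)stannane
Conditions: KH, Bu3SnCH2I, THF, 0 °C to rt
Reagents that add atoms: (iodomethyl)tributylstannane, CCCC[Sn](CCCC)(CCCC)CI
Why: Williamson etherification of the potassium alkoxide with the α-stannyl iodide installs the carbanion precursor for the Still–Wittig rearrangement.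

Step 9
Reactants: 10 tributyl({[(1R,4S)-4-(TIPSO)cyclopent-2-en-1-yl]oxy}methyl)stannane
Product: 11 [(1S,5S)-5-(TIPSO)cyclopent-2-en-1-yl]methanol
Conditions: n-BuLi, THF, −78 °C
Reagents that add atoms: none
Why: Still–Wittig [2,3]-sigmatropic rearrangement; tin–lithium exchange gives the α-alkoxy carbanion, which bonds to the alkene terminus through a five-centre suprafacial transition state. The carbon is therefore delivered to the face that carried the oxygen, cis to the TIPS ether, which sets C8a.

Step 10
Reactants: 11 [(1S,5S)-5-(TIPSO)cyclopent-2-en-1-yl]methanol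
Product: 12 tert-butyldimethyl{[(1S,5S)-5-(TIPSO)cyclopent-2-en-1-yl]methoxy}silane
Conditions: t-BuMe2SiCl, imidazole, DMF, rt
Reagents that add atoms: tert-butyldimethylsilyl chloride, CC(C)(C)[Si](C)(C)Cl
Why: Silylation of the primary alcohol, which must be masked until ring A is closed.

Step 11
Reactants: 12 tert-butyldimethyl{[(1S,5S)-5-(TIPSO)cyclopent-2-en-1-yl]methoxy}silane
Product: 13 (1R,2R,3S,5S)-2-[(TBSO)methyl]-3-(TIPSO)-6-oxabicyclo[3.1.0]hexane
Conditions: mCPBA, NaHCO3, CH2Cl2, 0 °C
Reagents that add atoms: 3-chloroperoxybenzoic acid, OOC(=O)c1cccc(Cl)c1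
Why: Prilezhaev epoxidation; both silyloxy substituents sit on one face, so the peracid should add from the other.

Step 12
Reactants: 13 (1R,2R,3S,5S)-2-[(TBSO)methyl]-3-(TIPSO)-6-oxabicyclo[3.1.0]hexane
Product: 15 (1S,4S,5R)-5-[(TBSO)methyl]-4-(TIPSO)cyclopent-2-en-1-ol, via hydroxy selenide 14 (not isolated)
Conditions: (PhSe)2, NaBH4, EtOH, 0 °C to reflux; then H2O2, pyridine, THF, 0 °C to rt
Reagents that add atoms: none
Why: Organoselenium conversion of an epoxide into an allylic alcohol; the selenolate opens the epoxide by SN2 at the carbon remote from the hydroxymethyl-bearing centre. The selenoxide then eliminates syn towards the ring methylene and away from the carbinol, which places the oxygen on C4a and the alkene at C5=C6.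

Step 13
Reactants: 15 (1S,4S,5R)-5-[(TBSO)methyl]-4-(TIPSO)cyclopent-2-en-1-ol
Product: 16 (4S,5S)-5-[(TBSO)methyl]-4-(TIPSO)cyclopent-2-en-1-one
Conditions: Dess–Martin periodinane, NaHCO3, CH2Cl2, rt
Reagents that add atoms: none
Why: Buffered Dess–Martin oxidation of an allylic alcohol; the neutral medium should spare the epimerisable α′-centre and the β-silyloxy groups.

Step 14
Reactants: 16 (4S,5S)-5-[(TBSO)methyl]-4-(TIPSO)cyclopent-2-en-1-one
Product: 17 (4R,5S)-2-chloro-5-[(TBSO)methyl]-4-(TIPSO)cyclopent-2-en-1-one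
Conditions: PhICl2, pyridine, CH2Cl2, 0 °C to rt
Reagents that add atoms: iodobenzene dichloride, ClI(Cl)c1ccccc1
Why: α-Chlorination of an enone by addition–elimination; chlorine adds across the enone double bond and pyridine removes the acidic α-hydrogen with loss of the β-chloride. The chlorine enters before any electron-rich alkene is present.

Step 15
Reactants: 6 trimethyl[(3E,5E,7R,8S)-8-(TBSO)-5,7-dimethylnona-3,5-dien-1-yn-1-yl]silane, 17 (4R,5S)-2-chloro-5-[(TBSO)methyl]-4-(TIPSO)cyclopent-2-en-1-one
Product: 19 (1R,4R,5S)-2-chloro-1-[(3E,5E,7R,8S)-8-(TBSO)-5,7-dimethylnona-3,5-dien-1-yn-1-yl]-5-[(TBSO)methyl]-4-(TIPSO)cyclopent-2-en-1-ol, via lithium acetylide 18 (not isolated)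
Conditions: MeLi·LiBr, THF, 0 °C to rt; CeCl3, then 17, −78 °C
Reagents that add atoms: none
Why: Desilylative lithiation of the alkynylsilane, then 1,2-addition of the acetylide to the enone carbonyl; CeCl3 tempers the basicity so that the α′-hydrogen with its two β-silyloxy groups is not removed. The new carbinol centre is lost in step 16, so its configuration (attack anti to the hydroxymethyl arm is expected) is immaterial.

Step 16
Reactants: 19 (1R,4R,5S)-2-chloro-1-[(3E,5E,7R,8S)-8-(TBSO)-5,7-dimethylnona-3,5-dien-1-yn-1-yl]-5-[(TBSO)methyl]-4-(TIPSO)cyclopent-2-en-1-ol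
Product: 20 (4S,5R)-2-chloro-3-[(3E,5E,7R,8S)-8-(TBSO)-5,7-dimethylnona-3,5-dien-1-yn-1-yl]-4-[(TBSO)methyl]-5-(TIPSO)cyclopent-2-en-1-one
Conditions: pyridinium chlorochromate [C5H5NH][CrO3Cl], NaOAc, 4 Å sieves, CH2Cl2, rt
Reagents that add atoms: pyridinium chlorochromate, [O-][Cr](=O)(=O)Cl.c1cc[nH+]cc1
Why: Babler–Dauben oxidative transposition; the tertiary chromate ester undergoes a [3,3] shift that places a chromium-bound oxygen on C6 (the original hydroxyl oxygen leaves with chromium), and oxidation of the secondary chromate gives the enone with the double bond at C4a=C5. The C8 and C8a centres are not involved.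

Step 17
Reactants: 20 (4S,5R)-2-chloro-3-[(3E,5E,7R,8S)-8-(TBSO)-5,7-dimethylnona-3,5-dien-1-yn-1-yl]-4-[(TBSO)methyl]-5-(TIPSO)cyclopent-2-en-1-one, 21 ethyl vinyl ether
Product: 24 1-[(1S,4S,5R)-2-chloro-1-hydroxy-3-[(3E,5E,7R,8S)-8-(TBSO)-5,7-dimethylnona-3,5-dien-1-yn-1-yl]-4-[(TBSO)methyl]-5-(TIPSO)cyclopent-2-en-1-yl]ethan-1-one, via 1-ethoxyvinyllithium 22 (not isolated), via enol ether adduct 23 (not isolated)
Conditions: 21, t-BuLi, THF, −78 to 0 °C; 20, −78 °C; aq. oxalic acid, THF, 0 °C
Reagents that add atoms: water, O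
Why: 1,2-Addition of an acyl anion equivalent followed by mild enol ether hydrolysis, the classical entry to 1-acylcycloalkanols. The hard organolithium should attack the carbonyl rather than the ynenone termini, and it should come from the face opposite the C8 silyloxy group and the C1 arm, so the acetyl group ends trans and the hydroxyl cis to O8.

Step 18
Reactants: 24 1-[(1S,4S,5R)-2-chloro-1-hydroxy-3-[(3E,5E,7R,8S)-8-(TBSO)-5,7-dimethylnona-3,5-dien-1-yn-1-yl]-4-[(TBSO)methyl]-5-(TIPSO)cyclopent-2-en-1-yl]ethan-1-one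
Product: 25 (4S,5R,6R)-2-chloro-6-hydroxy-6-methyl-3-[(3E,5E,7R,8S)-8-(TBSO)-5,7-dimethylnona-3,5-dien-1-yn-1-yl]-4-[(TBSO)methyl]-5-(TIPSO)cyclohex-2-en-1-one
Conditions: Al(Ot-Bu)3, toluene, 80 °C
Reagents that add atoms: none
Why: Alkoxide exchange puts aluminium on the C6 oxygen and the metal also binds the acetyl oxygen, so the two C–O bonds are held syn in a five-membered chelate. In this geometry the ring bonds C6–C5 and C6–C8 flank the two faces of the acetyl carbonyl, and C8 shifts with its bonding pair from C6 to C7 while C6 becomes the ketone; this is the α-ketol (acyloin) rearrangement of a 1-acylcycloalkanol, the reaction type of the D-homoannulation of 17-hydroxy-20-keto steroids. Ring B is formed not by a cyclisation but by one-carbon enlargement of the cyclopentene through this 1,2-shift, so no exo or endo mode applies. C8 migrates with retention; because the chelate holds the carbonyl oxygen on the side of the C6 oxygen, which is cis to the C8 silyloxy group, C8 bonds to the acetyl face that leaves the new C7 hydroxyl cis to O8 and the methyl trans (7R), the controlling elements being the C6 configuration from step 17 and the chelate. The step needs migration of C8 and not of the vinylic C5: the rearrangement is reversible, only the C8 shift gives a six-membered ketone conjugated with the chloro-enyne, and the deconjugated isomer from C5 migration can return to 24. The TIPS group blocks silyl transfer to the neighbouring aluminium alkoxide, and Al(Ot-Bu)3 has no hydride to give for a Meerwein–Ponndorf reduction.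

Step 19
Reactants: 25 (4S,5R,6R)-2-chloro-6-hydroxy-6-methyl-3-[(3E,5E,7R,8S)-8-(TBSO)-5,7-dimethylnona-3,5-dien-1-yn-1-yl]-4-[(TBSO)methyl]-5-(TIPSO)cyclohex-2-en-1-one
Product: 26 (4S,5R,6R)-2-chloro-5,6-dihydroxy-4-(hydroxymethyl)-3-[(3E,5E,7R,8S)-8-hydroxy-5,7-dimethylnona-3,5-dien-1-yn-1-yl]-6-methylcyclohex-2-en-1-one
Conditions: HF·pyridine, pyridine, THF, 0 °C to rt
Reagents that add atoms: none
Why: Fluoride-driven cleavage of all three silyl ethers under buffered conditions that the ynenone and the α-ketol should tolerate; any 27 formed by spontaneous closure at this stage is carried forward.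

Step 20
Reactants: 26 (4S,5R,6R)-2-chloro-5,6-dihydroxy-4-(hydroxymethyl)-3-[(3E,5E,7R,8S)-8-hydroxy-5,7-dimethylnona-3,5-dien-1-yn-1-yl]-6-methylcyclohex-2-en-1-one
Product: 27 (7R,8R,8aS)-5-chloro-7,8-dihydroxy-3-[(1E,3E,5R,6S)-6-hydroxy-3,5-dimethylhepta-1,3-dien-1-yl]-7-methyl-8,8a-dihydro-1H-isochromen-6(7H)-one
Conditions: Ph3PAuNTf2 (5 mol %), CH2Cl2, 0 °C to rt
Reagents that add atoms: none
Why: Gold-catalysed 6-endo-dig hydroalkoxylation (cycloisomerisation) of an alkynyl alcohol; the π-activated alkyne is attacked at C3, the carbon that bears the donor diene and is remote from the electron-poor C4a, and protodeauration gives the C3=C4 enol ether. No stereocentre is formed or touched.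

## Compound list

1 | ethyl (S)-3-hydroxybutanoate | CCOC(=O)C[C@H](C)O | starting material
2 | ethyl (2S,3S)-3-hydroxy-2-methylbutanoate | CCOC(=O)[C@@H](C)[C@H](C)O | intermediate
3 | ethyl (2S,3S)-3-(TBSO)-2-methylbutanoate | CCOC(=O)[C@@H](C)[C@H](C)O[Si](C)(C)C(C)(C)C | intermediate
4 | (2S,3S)-3-(TBSO)-2-methylbutanal | O=C[C@@H](C)[C@H](C)O[Si](C)(C)C(C)(C)C | intermediate
5 | (2E,4R,5S)-5-(TBSO)-2,4-dimethylhex-2-enal | O=C/C(C)=C/[C@@H](C)[C@H](C)O[Si](C)(C)C(C)(C)C | intermediate
6 | trimethyl[(3E,5E,7R,8S)-8-(TBSO)-5,7-dimethylnona-3,5-dien-1-yn-1-yl]silane | CC(/C=C/C#C[Si](C)(C)C)=C\[C@@H](C)[C@H](C)O[Si](C)(C)C(C)(C)C | intermediate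
7 | (1S,4R)-cis-4-acetoxycyclopent-2-en-1-ol | CC(=O)O[C@H]1C=C[C@@H](O)C1 | starting material
8 | (1R,4S)-4-(TIPSO)cyclopent-2-en-1-yl acetate | CC(=O)O[C@H]1C=C[C@@H](O[Si](C(C)C)(C(C)C)C(C)C)C1 | intermediate
9 | (1R,4S)-4-(TIPSO)cyclopent-2-en-1-ol | O[C@H]1C=C[C@@H](O[Si](C(C)C)(C(C)C)C(C)C)C1 | intermediate
10 | tributyl({[(1R,4S)-4-(TIPSO)cyclopent-2-en-1-yl]oxy}methyl)stannane | CCCC[Sn](CCCC)(CCCC)CO[C@H]1C=C[C@@H](O[Si](C(C)C)(C(C)C)C(C)C)C1 | intermediate
11 | [(1S,5S)-5-(TIPSO)cyclopent-2-en-1-yl]methanol | C1=CC[C@H](O[Si](C(C)C)(C(C)C)C(C)C)[C@@H]1CO | intermediate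
12 | tert-butyldimethyl{[(1S,5S)-5-(TIPSO)cyclopent-2-en-1-yl]methoxy}silane | C1=CC[C@H](O[Si](C(C)C)(C(C)C)C(C)C)[C@@H]1CO[Si](C)(C)C(C)(C)C | intermediate
13 | (1R,2R,3S,5S)-2-[(TBSO)methyl]-3-(TIPSO)-6-oxabicyclo[3.1.0]hexane, epoxide anti to both silyloxy groups | O1[C@H]2C[C@H](O[Si](C(C)C)(C(C)C)C(C)C)[C@H](CO[Si](C)(C)C(C)(C)C)[C@@H]12 | intermediate
14 | (1R,2R,3S,5R)-2-[(TBSO)methyl]-5-(phenylselanyl)-3-(TIPSO)cyclopentan-1-ol (hydroxy selenide) | O[C@H]1[C@H]([Se]c2ccccc2)C[C@H](O[Si](C(C)C)(C(C)C)C(C)C)[C@@H]1CO[Si](C)(C)C(C)(C)C | intermediate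
15 | (1S,4S,5R)-5-[(TBSO)methyl]-4-(TIPSO)cyclopent-2-en-1-ol | O[C@H]1C=C[C@H](O[Si](C(C)C)(C(C)C)C(C)C)[C@@H]1CO[Si](C)(C)C(C)(C)C | intermediate
16 | (4S,5S)-5-[(TBSO)methyl]-4-(TIPSO)cyclopent-2-en-1-one | O=C1C=C[C@H](O[Si](C(C)C)(C(C)C)C(C)C)[C@@H]1CO[Si](C)(C)C(C)(C)C | intermediate
17 | (4R,5S)-2-chloro-5-[(TBSO)methyl]-4-(TIPSO)cyclopent-2-en-1-one | O=C1C(Cl)=C[C@H](O[Si](C(C)C)(C(C)C)C(C)C)[C@@H]1CO[Si](C)(C)C(C)(C)C | intermediate
18 | [(3E,5E,7R,8S)-8-(TBSO)-5,7-dimethylnona-3,5-dien-1-yn-1-yl]lithium (lithium acetylide) | CC(/C=C/C#C[Li])=C\[C@@H](C)[C@H](C)O[Si](C)(C)C(C)(C)C | intermediate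
19 | (1R,4R,5S)-2-chloro-1-[(3E,5E,7R,8S)-8-(TBSO)-5,7-dimethylnona-3,5-dien-1-yn-1-yl]-5-[(TBSO)methyl]-4-(TIPSO)cyclopent-2-en-1-ol (expected major C1 epimer) | CC(/C=C/C#C[C@@]1(O)C(Cl)=C[C@H](O[Si](C(C)C)(C(C)C)C(C)C)[C@@H]1CO[Si](C)(C)C(C)(C)C)=C\[C@@H](C)[C@H](C)O[Si](C)(C)C(C)(C)C | intermediate
20 | (4S,5R)-2-chloro-3-[(3E,5E,7R,8S)-8-(TBSO)-5,7-dimethylnona-3,5-dien-1-yn-1-yl]-4-[(TBSO)methyl]-5-(TIPSO)cyclopent-2-en-1-one | CC(/C=C/C#CC1=C(Cl)C(=O)[C@H](O[Si](C(C)C)(C(C)C)C(C)C)[C@@H]1CO[Si](C)(C)C(C)(C)C)=C\[C@@H](C)[C@H](C)O[Si](C)(C)C(C)(C)C | intermediate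
21 | ethyl vinyl ether | C=COCC | starting material
22 | 1-ethoxyvinyllithium | [Li]C(=C)OCC | intermediate
23 | (1S,4S,5R)-2-chloro-1-(1-ethoxyvinyl)-3-[(3E,5E,7R,8S)-8-(TBSO)-5,7-dimethylnona-3,5-dien-1-yn-1-yl]-4-[(TBSO)methyl]-5-(TIPSO)cyclopent-2-en-1-ol (enol ether adduct) | CC(/C=C/C#CC1=C(Cl)[C@@](O)(C(=C)OCC)[C@H](O[Si](C(C)C)(C(C)C)C(C)C)[C@@H]1CO[Si](C)(C)C(C)(C)C)=C\[C@@H](C)[C@H](C)O[Si](C)(C)C(C)(C)C | intermediate
24 | 1-[(1S,4S,5R)-2-chloro-1-hydroxy-3-[(3E,5E,7R,8S)-8-(TBSO)-5,7-dimethylnona-3,5-dien-1-yn-1-yl]-4-[(TBSO)methyl]-5-(TIPSO)cyclopent-2-en-1-yl]ethan-1-one | CC(/C=C/C#CC1=C(Cl)[C@@](O)(C(C)=O)[C@H](O[Si](C(C)C)(C(C)C)C(C)C)[C@@H]1CO[Si](C)(C)C(C)(C)C)=C\[C@@H](C)[C@H](C)O[Si](C)(C)C(C)(C)C | intermediate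
25 | (4S,5R,6R)-2-chloro-6-hydroxy-6-methyl-3-[(3E,5E,7R,8S)-8-(TBSO)-5,7-dimethylnona-3,5-dien-1-yn-1-yl]-4-[(TBSO)methyl]-5-(TIPSO)cyclohex-2-en-1-one | CC(/C=C/C#CC1=C(Cl)C(=O)[C@](C)(O)[C@H](O[Si](C(C)C)(C(C)C)C(C)C)[C@@H]1CO[Si](C)(C)C(C)(C)C)=C\[C@@H](C)[C@H](C)O[Si](C)(C)C(C)(C)C | intermediate
26 | (4S,5R,6R)-2-chloro-5,6-dihydroxy-4-(hydroxymethyl)-3-[(3E,5E,7R,8S)-8-hydroxy-5,7-dimethylnona-3,5-dien-1-yn-1-yl]-6-methylcyclohex-2-en-1-one | CC(/C=C/C#CC1=C(Cl)C(=O)[C@](C)(O)[C@H](O)[C@@H]1CO)=C\[C@@H](C)[C@H](C)O | intermediate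
27 | (7R,8R,8aS)-5-chloro-7,8-dihydroxy-3-[(1E,3E,5R,6S)-6-hydroxy-3,5-dimethylhepta-1,3-dien-1-yl]-7-methyl-8,8a-dihydro-1H-isochromen-6(7H)-one | CC(/C=C/C1=CC2=C(Cl)C(=O)[C@](C)(O)[C@H](O)[C@@H]2CO1)=C\[C@@H](C)[C@H](C)O | target

## Step count and least certain steps

Total: 20 steps. Longest linear sequence: 15 steps (steps 6 to 20, from 7). The side chain takes 5 steps (steps 1 to 5) and joins in step 15.

Step 18 (key step). What may go wrong: migration of the vinylic C5 instead of C8, or loss of the C7 configuration by repeated reversible shifts under thermodynamic control, since the bare ynenone offers only a moderate energetic preference for the conjugated product. Fallback, setting out from 24 and rejoining at 27: ring A is closed before the ring enlargement. Brief treatment of 24 with buffered HF·pyridine at 0 °C should remove only the primary silyl ether and give the C1 alcohol F1. Ph3PAuNTf2 should then close ring A to the cyclopenta[c]pyran ketol F2. Al(Ot-Bu)3 should rearrange F2 to the bicyclic silyl ether F3. In F3 the new C6 ketone is the terminus of the vinylogous ester O2–C3=C4–C4a=C5, so the pull towards C8 migration is much stronger. HF·pyridine then gives 27.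

Step 16. What may go wrong: ionisation of the tertiary, propargylic and allylic alcohol under the acidic chromium reagent, or a slow [3,3] shift because of the chlorine on the central carbon, leading to elimination or rearrangement on the alkyne side. Fallback, from 19 to 20: a catalytic amount of Ph3SiOReO3 in ether at low temperature should move the hydroxyl suprafacially to C6 through the perrhenate ester, driven by enyne conjugation, and give the secondary allylic alcohol F4. Dess–Martin periodinane then oxidises F4 to 20.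

Step 9. What may go wrong: competing [1,2]-shift or incomplete rearrangement, because the new bond forms next to and cis to the bulky silyloxy group. Fallback, from 9 to 11: heating 9 with N,N-dimethylformamide dimethyl acetal should give, by [2,3]-sigmatropic rearrangement of the formamide acetal on the same face, the amide F5. LiH2NBH3 then reduces F5 to 11.

Step 14. What may go wrong: epimerisation at the α′-carbon or β-elimination of a silyloxy group under the amine, or over-chlorination. Fallback, from 16 to 17: Weitz–Scheffer epoxidation (H2O2, NaOH, MeOH, −20 °C) should give the epoxy ketone F6 with the oxirane anti to the C4 silyloxy group. Anhydrous HCl in CHCl3 at 0 °C should then open it at the α-carbon and dehydrate to 17.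

Step 20. What may go wrong: competing 5-exo closure at C4, or decomposition of the dienol ether in the presence of the cationic gold complex. Fallback, from 26 to 27 without new compounds: nucleophilic catalysis instead of π-acid catalysis. DABCO (or PBu3) in CH2Cl2 should add to C3 of the ynenone, the C1 hydroxyl should then add to the resulting vinyl-onium enolate, and loss of the catalyst should give 27.

## Further compounds

F1 | step 18 | 1-[(1S,4S,5R)-2-chloro-1-hydroxy-4-(hydroxymethyl)-3-[(3E,5E,7R,8S)-8-(TBSO)-5,7-dimethylnona-3,5-dien-1-yn-1-yl]-5-(TIPSO)cyclopent-2-en-1-yl]ethan-1-one | CC(/C=C/C#CC1=C(Cl)[C@@](O)(C(C)=O)[C@H](O[Si](C(C)C)(C(C)C)C(C)C)[C@@H]1CO)=C\[C@@H](C)[C@H](C)O[Si](C)(C)C(C)(C)C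
F2 | step 18 | 1-[(6S,7R,7aS)-4-chloro-6-hydroxy-3-[(1E,3E,5R,6S)-6-(TBSO)-3,5-dimethylhepta-1,3-dien-1-yl]-7-(TIPSO)-1,6,7,7a-tetrahydrocyclopenta[c]pyran-6-yl]ethan-1-one, written here with the chlorine on the ring carbon next to the carbinol | CC(/C=C/C1=CC2=C(Cl)[C@@](O)(C(C)=O)[C@H](O[Si](C(C)C)(C(C)C)C(C)C)[C@@H]2CO1)=C\[C@@H](C)[C@H](C)O[Si](C)(C)C(C)(C)C
F3 | step 18 | (7R,8R,8aS)-5-chloro-7-hydroxy-7-methyl-3-[(1E,3E,5R,6S)-6-(TBSO)-3,5-dimethylhepta-1,3-dien-1-yl]-8-(TIPSO)-8,8a-dihydro-1H-isochromen-6(7H)-one | CC(/C=C/C1=CC2=C(Cl)C(=O)[C@](C)(O)[C@H](O[Si](C(C)C)(C(C)C)C(C)C)[C@@H]2CO1)=C\[C@@H](C)[C@H](C)O[Si](C)(C)C(C)(C)C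
F4 | step 16 | (1R,4S,5R)-2-chloro-3-[(3E,5E,7R,8S)-8-(TBSO)-5,7-dimethylnona-3,5-dien-1-yn-1-yl]-4-[(TBSO)methyl]-5-(TIPSO)cyclopent-2-en-1-ol | CC(/C=C/C#CC1=C(Cl)[C@H](O)[C@H](O[Si](C(C)C)(C(C)C)C(C)C)[C@@H]1CO[Si](C)(C)C(C)(C)C)=C\[C@@H](C)[C@H](C)O[Si](C)(C)C(C)(C)C
F5 | step 9 | (1R,5S)-N,N-dimethyl-5-(TIPSO)cyclopent-2-ene-1-carboxamide | CN(C)C(=O)[C@@H]1C=CC[C@@H]1O[Si](C(C)C)(C(C)C)C(C)C
F6 | step 14 | 3-[(TBSO)methyl]-4-(TIPSO)-6-oxabicyclo[3.1.0]hexan-2-one, the 2,3-epoxide of 16 with the oxirane anti to the C4 silyloxy group | O=C1[C@H]2O[C@H]2[C@H](O[Si](C(C)C)(C(C)C)C(C)C)[C@@H]1CO[Si](C)(C)C(C)(C)C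
F0 | step 20 | none | none
A1 | alternative 1 | acyclic ynedione with the C7/C8 acetonide and a vinyl group on C8 | CC(/C=C/C(=O)CC#CC(=O)[C@]1(C)OC(C)(C)O[C@@H]1C=C)=C\[C@@H](C)[C@H](C)O[Si](C)(C)C(C)(C)C
A2 | alternative 1 | 1,3-diacylallene isomer of A1 (either helicity) | CC(/C=C/C(=O)C=C=CC(=O)[C@]1(C)OC(C)(C)O[C@@H]1C=C)=C\[C@@H](C)[C@H](C)O[Si](C)(C)C(C)(C)C
A3 | alternative 1 | 5-deschloro bicyclic core as C7/C8 acetonide and side-chain TBS ether | CC(/C=C/C1=CC2=CC(=O)[C@]3(C)OC(C)(C)O[C@@H]3[C@@H]2CO1)=C\[C@@H](C)[C@H](C)O[Si](C)(C)C(C)(C)C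
A4 | alternative 2 | ring B enol triflate: 2-chloro-3-triflyloxy-cyclohex-2-enone with C7/C8 acetonide and free C1 hydroxyl | OC[C@@H]1C(OS(=O)(=O)C(F)(F)F)=C(Cl)C(=O)[C@]2(C)OC(C)(C)O[C@H]12
A5 | alternative 2 | (2S,3R,4E,6E)-3,5-dimethylnona-4,6-dien-8-yn-2-ol | CC(/C=C/C#C)=C\[C@@H](C)[C@H](C)O
A6 | alternative 2 | target as its C7/C8 acetonide | CC(/C=C/C1=CC2=C(Cl)C(=O)[C@]3(C)OC(C)(C)O[C@@H]3[C@@H]2CO1)=C\[C@@H](C)[C@H](C)O
A7 | alternative 3 | C4 triphenylphosphonium bromide of ring B (C7/C8 acetonide) carrying the side-chain dienoate ester on O1 | CC(/C=C/C(=O)OC[C@@H]1C(C[P+](c2ccccc2)(c2ccccc2)c2ccccc2)=C(Cl)C(=O)[C@]2(C)OC(C)(C)O[C@H]12)=C\[C@@H](C)[C@H](C)O[Si](C)(C)C(C)(C)C.[Br-]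
A8 | alternative 3 | target as C7/C8 acetonide and side-chain TBS ether | CC(/C=C/C1=CC2=C(Cl)C(=O)[C@]3(C)OC(C)(C)O[C@@H]3[C@@H]2CO1)=C\[C@@H](C)[C@H](C)O[Si](C)(C)C(C)(C)C
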